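A small charge of substrate sent more of itself to the ring side than a large one: at 3.0 min ring and isomer of the product held 43.0 % of the alpha charge but 18.6 % of the theta charge.

| flask | substrate | remark | time |
|---|---|---|---|
| alpha | 0.025 M | run made earlier |  |
| theta | 0.10 M | run made earlier |  |
| flask | 0.050 M |  | 3.0 min |

| run | time / min | isomer of the product / % | open trimer / % | open dimer / % | ring / % | substrate / % |
|---|---|---|---|---|---|---|
| alpha | 0.500 | 0.6 | 5.7 | 25.6 | 17.3 | 51.7 |
| alpha | 1.00 | 2.4 | 11.8 | 29.4 | 25.1 | 29.7 |
| alpha | 1.50 | 4.5 | 16.3 | 29.7 | 29.8 | 19.6 |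
| alpha | 2.00 | 6.3 | 19.0 | 30.3 | 31.6 | 12.6 |
| alpha | 2.50 | 8.4 | 20.3 | 28.7 | 33.4 | 9.4 |
| alpha | 3.00 | 9.6 | 21.6 | 28.5 | 33.4 | 6.8 |
| alpha | 4.00 | 10.5 | 24.1 | 27.7 | 34.8 | 3.7 |
| theta | 0.200 | 1.1 | 13.1 | 34.1 | 6.4 | 47.6 |
| theta | 0.500 | 0.6 | 28.4 | 37.3 | 11.0 | 21.4 |
| theta | 1.00 | 2.5 | 40.8 | 34.3 | 13.7 | 10.1 |
| theta | 1.50 | 1.9 | 46.6 | 31.5 | 14.7 | 5.1 |
| theta | 2.00 | 2.7 | 48.9 | 30.2 | 14.6 | 2.9 |
| theta | 3.00 | 4.3 | 50.7 | 29.7 | 14.3 | 1.3 |
| theta | 4.00 | 5.6 | 52.6 | 29.0 | 13.7 | 0.5 |

(scatter of a reading: 0.5 percentage points)

1. the species that holds most of what was charged as substrate, at 3.0 min (substrate / ring / isomer of the product / open dimer / open trimer)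
2. the largest share itself, whichever of these holds it, in percent of the substrate charged

- a species is counted by the substrate in it: one open dimer counts as two
- a species is counted by the substrate in it: one open trimer counts as three
- what was read earlier has a scatter of 0.5 percentage points, one standard deviation
- reactions considered so far: substrate -> ring; 2 substrate -> open dimer; substrate + open dimer -> open trimer; ring <-> isomer of the product

How much substrate had gone? The flask's charge was the geometric mean of the other two, so I took the same mean of what was left, 2.97 %.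

How did the loss split? Ring formation is first order in substrate, open dimer formation second order, so I divided open trimer plus open dimer by ring plus isomer of the product, then by the charge. Alpha gave 46.6 M⁻¹, theta 43.2 M⁻¹. Their mean, the partition number g (a selectivity factor per molar), was 44.9 M⁻¹. I put the flask's ring side at what had gone over one plus g times the charge: 29.9 %.

How did the open chains divide? At 3.0 min open dimer read 28.5 % in alpha and 29.7 % in theta, so I took 29.1 % for the flask, which left my estimate of open trimer at 38.0 %, more than open dimer or the ring side.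

The forecast said open trimer, 36 % (33 % to 39 %), below my figure, holding that “the oligomer-to-ring selectivity should scale roughly with concentration”.

The flask gave open trimer, 37.0 %.

    substrate → ring (k = 0.00850 s⁻¹)
    2 substrate → open dimer (k = 0.370 M⁻¹ s⁻¹)
    substrate + open dimer → open trimer (k = 0.510 M⁻¹ s⁻¹)
    ring ⇌ isomer of the product (K = 0.390, k = 0.00380 s⁻¹)

In the flask the open dimer step passed the midpoint of its turnover at 0.193 min, the ring step at 0.484 min. Open trimer still grew from 30.6 % to 37.0 % after 1.50 min, with 10.7 % substrate there at that time. Read at 50 s, the flask held 22.4 % as open trimer, less than its 34.7 % as open dimer, so a reading that early changes the answer on the species. The flask's own g at 3.0 min came to 44.8 M⁻¹. With 0.085 M charged and 1.3 % left, g gives a ring side of 20.5 %; that flask held 21.3 %.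

The numbers in the tables come from a simulation with constants of no real substance; the scatter is artificial.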